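**Plan** (prostanoid numbering: C1 = ester carbon, C4 = side-chain acetoxy carbon, C8/C12 = ring stereocentres, C9 = ring C=O, C10=C11 = ring olefin, C13–C20 = octenyl chain)
1. Retrosynthetic cuts, in order: C9–C10 (opens the ring), C12–C13 (at the fully substituted carbinol), C11–C12 (ynone), C5=C6 (metathesis), C8–C9 (auxiliary alkylation).
2. Enabling feature: in the ring C8–C9–C10–C11–C12 the olefin C10=C11 sits on the acetoxy-bearing quaternary C12 and C9 is a carbonyl, so the ring opened between C9 and C10 is a 4-alkynal (C9 aldehyde, C8, C12, C11≡C10–H). Its isomerisation by cationic monovalent rhodium (trans-hydroacylation) returns the enone without adding a reagent atom.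
3. Forward: the chain is built acyclic (C8 by alkylation, the C1–C5 lactone by cross-metathesis, the ynone, the C13–C20 unit at C12, Z-olefin, ester and acetates) and the only ring closes in the last step.
4. Closing last keeps the β-acetoxy ketone, with its acidic C8–H, away from every other reagent; the cis relation of the two side chains is fixed in the open chain and not by ring thermodynamics.
5. Stereochemistry: C4 from the L-glutamic-acid-derived lactone 1; C8 from (S)-4-benzyloxazolidinone alkylation; C12 by 1,2-induction from C8 through a magnesium chelate; 5E from metathesis; 14Z from Lindlar reduction.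

Key step: step 16

Remark: 4-methoxybenzyl chloromethyl ether (7) and [Rh(dppe)]2(BF4)2 are treated as purchasable; the rhodium dimer is otherwise obtained by hydrogenating [Rh(nbd)(dppe)]BF4 in acetone just before use.

Step 1
Reactants: 1 (S)-5-(hydroxymethyl)dihydrofuran-2(3H)-one
Product: 2 (S)-5-oxotetrahydrofuran-2-carbaldehyde
Conditions: TEMPO (cat.), PhI(OAc)2, CH2Cl2, rt; acetic acid removed with toluene, crude used directly
Reagents that add atoms: none
Why: TEMPO-catalysed oxidation of a primary alcohol should stop at the aldehyde and leave the C4 stereocentre untouched.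

Step 2
Reactants: 2 (S)-5-oxotetrahydrofuran-2-carbaldehyde
Product: 3 (S)-5-vinyldihydrofuran-2(3H)-one
Conditions: Ph3PCH3Br, KOtBu, THF, 0 °C; then 2, −78 → 0 °C
Reagents that add atoms: methyltriphenylphosphonium bromide C[P+](c1ccccc1)(c1ccccc1)c1ccccc1.[Br-]
Why: Wittig methylenation with a non-stabilised ylide at low temperature should give the vinyl lactone while limiting epimerisation of the α-acyloxy aldehyde.

Step 3
Reactants: 4 (S)-4-benzyloxazolidin-2-one; 5 pent-4-enoyl chloride
Product: 6 (S)-4-benzyl-3-(pent-4-enoyl)oxazolidin-2-one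
Conditions: n-BuLi, THF, −78 °C; then 5, −78 → 0 °C
Reagents that add atoms: none
Why: N-acylation of the lithiated oxazolidinone by the acid chloride is a standard way to load the auxiliary.

Step 4
Reactants: 6 (S)-4-benzyl-3-(pent-4-enoyl)oxazolidin-2-one; 7 4-methoxybenzyl chloromethyl ether
Product: 8 (S)-4-benzyl-3-[(R)-2-{[(4-methoxybenzyl)oxy]methyl}pent-4-enoyl]oxazolidin-2-one
Conditions: NaHMDS, THF, −78 °C; then 7, −78 → −40 °C
Reagents that add atoms: none
Why: Evans asymmetric alkylation, in which the chelated Z-enolate should be attacked by the chloromethyl ether on the face opposite the benzyl group, sets C8.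

Step 5
Reactants: 8 (S)-4-benzyl-3-[(R)-2-{[(4-methoxybenzyl)oxy]methyl}pent-4-enoyl]oxazolidin-2-one; 3 (S)-5-vinyldihydrofuran-2(3H)-one
Product: 9 (S)-4-benzyl-3-[(2R,4E)-2-{[(4-methoxybenzyl)oxy]methyl}-5-[(2S)-5-oxotetrahydrofuran-2-yl]pent-4-enoyl]oxazolidin-2-one
Conditions: 3 (3 equiv), second-generation Hoveyda–Grubbs catalyst RuCl2(H2IMes)(=CH-C6H4-2-OiPr) (5 mol%), CH2Cl2, 40 °C
Reagents that add atoms: none
Why: Olefin cross-metathesis of a terminal olefin with an allylically oxygenated vinyl partner should give the E C5=C6 olefin under thermodynamic control, at a stage where no other olefin or alkyne is present to divert the carbene.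

Step 6
Reactants: 9 (S)-4-benzyl-3-[(2R,4E)-2-{[(4-methoxybenzyl)oxy]methyl}-5-[(2S)-5-oxotetrahydrofuran-2-yl]pent-4-enoyl]oxazolidin-2-one
Product: 10 S-ethyl (2R,4E)-2-{[(4-methoxybenzyl)oxy]methyl}-5-[(2S)-5-oxotetrahydrofuran-2-yl]pent-4-enethioate
Conditions: EtSH, n-BuLi, THF, 0 °C
Reagents that add atoms: ethanethiol CCS
Why: Thiolate cleavage of the N-acyl oxazolidinone at the exocyclic carbonyl should give the thiol ester without epimerising C8 and return the auxiliary.

Step 7
Reactants: 10 S-ethyl (2R,4E)-2-{[(4-methoxybenzyl)oxy]methyl}-5-[(2S)-5-oxotetrahydrofuran-2-yl]pent-4-enethioate; 11 ethynyltrimethylsilane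
Product: 12 (5S)-5-[(1E,4R)-4-{[(4-methoxybenzyl)oxy]methyl}-5-oxo-7-(trimethylsilyl)hept-1-en-6-yn-1-yl]dihydrofuran-2(3H)-one
Conditions: 11 (3 equiv), PdCl2(dppf) (10 mol%), P(2-furyl)3 (25 mol%), CuI (1.7 equiv), Et3N, DMF, 50 °C, sealed tube
Reagents that add atoms: none
Why: Palladium/copper-mediated coupling of a thiol ester with a terminal alkyne (acyl Sonogashira-type) should form the C11–C12 bond without a hard nucleophile that would attack the lactone.

Step 8
Reactants: 13 oct-2-yn-1-ol
Product: 14 oct-2-yn-1-yl methanesulfonate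
Conditions: MsCl, Et3N, CH2Cl2, −20 °C
Reagents that add atoms: methanesulfonyl chloride CS(Cl)(=O)=O
Why: Sulfonylation of the primary propargylic alcohol provides the leaving group for the SN2' step.

Step 9
Reactants: 14 oct-2-yn-1-yl methanesulfonate
Product: 15 tributyl(octa-1,2-dien-3-yl)stannane
Conditions: Bu3SnH, LDA, THF, 0 °C; CuBr·SMe2, −78 °C; then 14, −78 °C
Reagents that add atoms: tributyltin hydride CCCC[SnH](CCCC)CCCC
Why: Anti-SN2' displacement of a propargylic mesylate by a stannylcopper reagent should give the 1,1-disubstituted allenylstannane.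

Step 10
Reactants: 12 (5S)-5-[(1E,4R)-4-{[(4-methoxybenzyl)oxy]methyl}-5-oxo-7-(trimethylsilyl)hept-1-en-6-yn-1-yl]dihydrofuran-2(3H)-one; 15 tributyl(octa-1,2-dien-3-yl)stannane
Product: 16 (5S)-5-[(1E,4R,5S)-5-hydroxy-4-{[(4-methoxybenzyl)oxy]methyl}-5-[(trimethylsilyl)ethynyl]tridec-1-en-7-yn-1-yl]dihydrofuran-2(3H)-one
Conditions: MgBr2·OEt2 (3 equiv), CH2Cl2, −78 °C; then 15 (2 equiv), −78 → −20 °C
Reagents that add atoms: none
Why: In this chelation-controlled SE2' propargylation with an allenylstannane, MgBr2 should tie the C12 carbonyl to the C9 PMB ether in a six-membered chelate so that the CH2 terminus of 15 adds opposite the C7 substituent on C8, which sets C12 with its oxygen anti to C7 and gives the 2-alkynyl rather than the allenyl carbinol.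

Step 11
Reactants: 16 (5S)-5-[(1E,4R,5S)-5-hydroxy-4-{[(4-methoxybenzyl)oxy]methyl}-5-[(trimethylsilyl)ethynyl]tridec-1-en-7-yn-1-yl]dihydrofuran-2(3H)-one
Product: 17 (5S)-5-[(1E,4R,5S,7Z)-5-hydroxy-4-{[(4-methoxybenzyl)oxy]methyl}-5-[(trimethylsilyl)ethynyl]trideca-1,7-dien-1-yl]dihydrofuran-2(3H)-one
Conditions: H2 (1 atm), Lindlar catalyst (Pd on CaCO3, Pb(OAc)2-poisoned), quinoline, EtOAc, rt
Reagents that add atoms: none
Why: Lindlar semi-hydrogenation should add H2 syn to the dialkyl alkyne to give the 14Z olefin, while the silyl-capped alkyne on the quaternary carbon reacts much more slowly.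

Step 12
Reactants: 17 (5S)-5-[(1E,4R,5S,7Z)-5-hydroxy-4-{[(4-methoxybenzyl)oxy]methyl}-5-[(trimethylsilyl)ethynyl]trideca-1,7-dien-1-yl]dihydrofuran-2(3H)-one
Product: 19 methyl (4S,5E,8R,9S,11Z)-9-ethynyl-4,9-dihydroxy-8-{[(4-methoxybenzyl)oxy]methyl}heptadeca-5,11-dienoate, via potassium carboxylate 18 (not isolated)
Conditions: KOH (2.5 equiv), THF/MeOH/H2O, rt; solid CO2 to pH 8, evaporate; MeI, DMF, rt; crude used directly
Reagents that add atoms: potassium hydroxide [K+].[OH-]; iodomethane CI
Why: Hydroxide should remove the alkynyl silyl group and saponify the lactone, and O-alkylation of the carboxylate with MeI under non-acidic conditions gives the methyl ester before the 4-hydroxy acid can relactonise.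

Step 13
Reactants: 19 methyl (4S,5E,8R,9S,11Z)-9-ethynyl-4,9-dihydroxy-8-{[(4-methoxybenzyl)oxy]methyl}heptadeca-5,11-dienoate
Product: 20 methyl (4S,5E,8R,9S,11Z)-4,9-diacetoxy-9-ethynyl-8-{[(4-methoxybenzyl)oxy]methyl}heptadeca-5,11-dienoate
Conditions: Ac2O (6 equiv), DMAP (1 equiv), Et3N, CH2Cl2, rt → 40 °C
Reagents that add atoms: acetic anhydride CC(=O)OC(C)=O
Why: DMAP-catalysed acylation should esterify the secondary allylic alcohol at once (closing off relactonisation) and the tertiary propargylic alcohol more slowly in the same operation.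

Step 14
Reactants: 20 methyl (4S,5E,8R,9S,11Z)-4,9-diacetoxy-9-ethynyl-8-{[(4-methoxybenzyl)oxy]methyl}heptadeca-5,11-dienoate
Product: 21 methyl (4S,5E,8R,9S,11Z)-4,9-diacetoxy-9-ethynyl-8-(hydroxymethyl)heptadeca-5,11-dienoate
Conditions: DDQ (1.3 equiv), CH2Cl2/pH 7 phosphate buffer, 0 °C; crude used directly
Reagents that add atoms: none
Why: Oxidative cleavage of the PMB ether by DDQ at neutral pH and low temperature should free the C9 alcohol without 1,3-acetyl migration from the C12 oxygen.

Step 15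
Reactants: 21 methyl (4S,5E,8R,9S,11Z)-4,9-diacetoxy-9-ethynyl-8-(hydroxymethyl)heptadeca-5,11-dienoate
Product: 22 methyl (4S,5E,8S,9S,11Z)-4,9-diacetoxy-9-ethynyl-8-formylheptadeca-5,11-dienoate
Conditions: Dess–Martin periodinane (1.3 equiv), NaHCO3, CH2Cl2, 0 °C → rt; crude used at once
Reagents that add atoms: none
Why: Dess–Martin oxidation gives the aldehyde without amine base, so neither C8 epimerisation nor β-elimination of the C12 acetate should occur.

Step 16
Reactants: 22 methyl (4S,5E,8S,9S,11Z)-4,9-diacetoxy-9-ethynyl-8-formylheptadeca-5,11-dienoate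
Product: 23 methyl (4S,5E)-4-acetoxy-7-[(1S,5R)-5-acetoxy-5-[(2Z)-oct-2-en-1-yl]-2-oxocyclopent-3-en-1-yl]hept-5-enoate
Conditions: [Rh(dppe)]2(BF4)2 (5 mol%), degassed acetone, rt
Reagents that add atoms: none
Why: Proposed new method: the closest known reaction type is the intramolecular trans-hydroacylation of 4-alkynals to cyclopent-2-enones catalysed by cationic monovalent rhodium diphosphine complexes, established for internal alkynes (including substrates with an oxygenated quaternary C3) but not for a terminal alkyne next to a propargylic ester with a second γ,δ-unsaturation in the same molecule. Mechanism: the C9–H bond of 22 adds oxidatively to [Rh(dppe)]+ to give an acyl rhodium hydride, the ethynyl group on C12 coordinates, the hydride is transferred to C11 in a net trans addition that places rhodium on C10 in a six-membered rhodacycle (Rh–C9–C8–C12–C11=C10), and C9–C10 reductive elimination releases 23. The ring C8–C9–C10–C11–C12 is thus closed in a formally 5-endo-dig mode, which the metal makes possible because the bond to C10 forms from the rhodacycle and not by direct attack of C9 on the alkyne. No stereocentre is created; C8 and C12 come from 22, and the neutral, base-free medium at room temperature should leave the C8–H (α to the acyl group and β to the C12 acetate) unepimerised and the acetate in place. The step needs chemoselectivity for the C10≡C11 alkyne over the C5=C6 olefin (also γ,δ to C9), over decarbonylation and over acyloxy migration: the alkyne is the better ligand for cationic rhodium and is pressed against the acyl group by the fully substituted C12, whereas the olefin is trans-1,2-disubstituted and flanked by the branched C4 acetate carbon, the slowest olefin type for rhodium hydroacylation, and ester migration at rhodium normally needs heating. The unproven element is the terminal C10–H, where the hindered propargylic carbon C12 should hold back vinylidene formation and alkyne oligomerisation.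

**Compound list**
1 | (S)-5-(hydroxymethyl)dihydrofuran-2(3H)-one | OC[C@@H]1CCC(=O)O1 | starting material
2 | (S)-5-oxotetrahydrofuran-2-carbaldehyde | O=C[C@@H]1CCC(=O)O1 | intermediate
3 | (S)-5-vinyldihydrofuran-2(3H)-one | C=C[C@@H]1CCC(=O)O1 | intermediate
4 | (S)-4-benzyloxazolidin-2-one | O=C1N[C@@H](Cc2ccccc2)CO1 | starting material
5 | pent-4-enoyl chloride | C=CCCC(Cl)=O | starting material
6 | (S)-4-benzyl-3-(pent-4-enoyl)oxazolidin-2-one | C=CCCC(=O)N1[C@@H](Cc2ccccc2)COC1=O | intermediate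
7 | 4-methoxybenzyl chloromethyl ether | COc1ccc(COCCl)cc1 | starting material
8 | (S)-4-benzyl-3-[(R)-2-{[(4-methoxybenzyl)oxy]methyl}pent-4-enoyl]oxazolidin-2-one | C=CC[C@H](COCc1ccc(OC)cc1)C(=O)N1[C@@H](Cc2ccccc2)COC1=O | intermediate
9 | (S)-4-benzyl-3-[(2R,4E)-2-{[(4-methoxybenzyl)oxy]methyl}-5-[(2S)-5-oxotetrahydrofuran-2-yl]pent-4-enoyl]oxazolidin-2-one | O=C1CC[C@@H](/C=C/C[C@H](COCc2ccc(OC)cc2)C(=O)N2[C@@H](Cc3ccccc3)COC2=O)O1 | intermediate
10 | S-ethyl (2R,4E)-2-{[(4-methoxybenzyl)oxy]methyl}-5-[(2S)-5-oxotetrahydrofuran-2-yl]pent-4-enethioate | O=C1CC[C@@H](/C=C/C[C@H](COCc2ccc(OC)cc2)C(=O)SCC)O1 | intermediate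
11 | ethynyltrimethylsilane | C#C[Si](C)(C)C | starting material
12 | (5S)-5-[(1E,4R)-4-{[(4-methoxybenzyl)oxy]methyl}-5-oxo-7-(trimethylsilyl)hept-1-en-6-yn-1-yl]dihydrofuran-2(3H)-one | O=C1CC[C@@H](/C=C/C[C@H](COCc2ccc(OC)cc2)C(=O)C#C[Si](C)(C)C)O1 | intermediate
13 | oct-2-yn-1-ol | CCCCCC#CCO | starting material
14 | oct-2-yn-1-yl methanesulfonate | CCCCCC#CCOS(C)(=O)=O | intermediate
15 | tributyl(octa-1,2-dien-3-yl)stannane | CCCCCC(=C=C)[Sn](CCCC)(CCCC)CCCC | intermediate
16 | (5S)-5-[(1E,4R,5S)-5-hydroxy-4-{[(4-methoxybenzyl)oxy]methyl}-5-[(trimethylsilyl)ethynyl]tridec-1-en-7-yn-1-yl]dihydrofuran-2(3H)-one | CCCCCC#CC[C@@](O)(C#C[Si](C)(C)C)[C@@H](COCc1ccc(OC)cc1)C/C=C/[C@@H]1CCC(=O)O1 | intermediate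
17 | (5S)-5-[(1E,4R,5S,7Z)-5-hydroxy-4-{[(4-methoxybenzyl)oxy]methyl}-5-[(trimethylsilyl)ethynyl]trideca-1,7-dien-1-yl]dihydrofuran-2(3H)-one | CCCCC/C=C\C[C@@](O)(C#C[Si](C)(C)C)[C@@H](COCc1ccc(OC)cc1)C/C=C/[C@@H]1CCC(=O)O1 | intermediate
18 | potassium (4S,5E,8R,9S,11Z)-9-ethynyl-4,9-dihydroxy-8-{[(4-methoxybenzyl)oxy]methyl}heptadeca-5,11-dienoate | CCCCC/C=C\C[C@@](O)(C#C)[C@@H](COCc1ccc(OC)cc1)C/C=C/[C@@H](O)CCC(=O)[O-].[K+] | intermediate
19 | methyl (4S,5E,8R,9S,11Z)-9-ethynyl-4,9-dihydroxy-8-{[(4-methoxybenzyl)oxy]methyl}heptadeca-5,11-dienoate | CCCCC/C=C\C[C@@](O)(C#C)[C@@H](COCc1ccc(OC)cc1)C/C=C/[C@@H](O)CCC(=O)OC | intermediate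
20 | methyl (4S,5E,8R,9S,11Z)-4,9-diacetoxy-9-ethynyl-8-{[(4-methoxybenzyl)oxy]methyl}heptadeca-5,11-dienoate | CCCCC/C=C\C[C@@](OC(C)=O)(C#C)[C@@H](COCc1ccc(OC)cc1)C/C=C/[C@@H](OC(C)=O)CCC(=O)OC | intermediate
21 | methyl (4S,5E,8R,9S,11Z)-4,9-diacetoxy-9-ethynyl-8-(hydroxymethyl)heptadeca-5,11-dienoate | CCCCC/C=C\C[C@@](OC(C)=O)(C#C)[C@@H](CO)C/C=C/[C@@H](OC(C)=O)CCC(=O)OC | intermediate
22 | methyl (4S,5E,8S,9S,11Z)-4,9-diacetoxy-9-ethynyl-8-formylheptadeca-5,11-dienoate | CCCCC/C=C\C[C@@](OC(C)=O)(C#C)[C@@H](C=O)C/C=C/[C@@H](OC(C)=O)CCC(=O)OC | intermediate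
23 | methyl (4S,5E)-4-acetoxy-7-[(1S,5R)-5-acetoxy-5-[(2Z)-oct-2-en-1-yl]-2-oxocyclopent-3-en-1-yl]hept-5-enoate | CCCCC/C=C\C[C@@]1(OC(C)=O)C=CC(=O)[C@H]1C/C=C/[C@H](CCC(=O)OC)OC(C)=O | target

**Count and risks**
Total steps: 16. Longest linear sequence: 12 (steps 3–7 and 10–16, or equally steps 1, 2, 5–7 and 10–16).

Steps most likely to fail:

1. Step 16 (bears the label). What may go wrong: insertion of the acyl rhodium hydride into the C5=C6 olefin instead of the alkyne, decarbonylation of the acyl rhodium species, or unproductive reaction at the terminal alkyne C–H. Fallback with known chemistry, setting out from 20 and returning at 23: 20 is iodinated at the alkyne terminus (N-iodosuccinimide, AgNO3 cat., acetone) to the iodoalkyne F1. F1 is reduced with diimide (2-nitrobenzenesulfonohydrazide, Et3N) to the (Z)-vinyl iodide F2. DDQ then frees the primary alcohol F3 and Dess–Martin oxidation gives the iodo aldehyde F4. An intramolecular Nozaki–Hiyama–Kishi reaction (CrCl2, NiCl2 cat., DMF) closes the same C9–C10 bond to give the cyclopentenol F5 as both C9 epimers, and Dess–Martin periodinane oxidises F5 to 23.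

2. Step 10. What may go wrong: slow addition of the stannane to the ketone, or incomplete chelation so that facial selectivity at C12 erodes. Fallback that builds the C13–C20 chain by aldol and olefination instead, setting out from 12 and returning at 19: a chelation-controlled Mukaiyama aldol addition of 1-(ethylthio)-1-(trimethylsilyloxy)ethene to 12 (TiCl4, CH2Cl2, −78 °C) gives the β-hydroxy thiol ester F6. F6 is silylated (TMSOTf, 2,6-lutidine) to the silyl ether F7 and a Fukuyama reduction (Et3SiH, Pd/C, acetone) gives the aldehyde F8. A Z-selective Wittig reaction with the ylide from hexyltriphenylphosphonium bromide and NaHMDS at −78 °C gives the Z-olefin silyl ether F9. The conditions of step 12 then remove both silyl groups, open the lactone and esterify, giving 19.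

3. Step 7. What may go wrong: epimerisation at C8 or β-elimination of the PMB ether under amine and heat, or slow coupling of the α-branched thiol ester. Fallback that reaches the ynone through the aldehyde, setting out from 10 and returning at 12: Fukuyama reduction of 10 (Et3SiH, Pd/C, acetone) gives the aldehyde F10. Lithium (trimethylsilyl)acetylide (from 11 and n-BuLi, THF, −78 °C) adds to the aldehyde much faster than to the lactone and gives the propargylic alcohol F11 as a mixture of C12 epimers. Dess–Martin periodinane oxidises F11 to 12.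

**Further compounds**
F1 | step 16 | methyl (4S,5E,8R,9S,11Z)-4,9-diacetoxy-9-(iodoethynyl)-8-{[(4-methoxybenzyl)oxy]methyl}heptadeca-5,11-dienoate | CCCCC/C=C\C[C@@](OC(C)=O)(C#CI)[C@@H](COCc1ccc(OC)cc1)C/C=C/[C@@H](OC(C)=O)CCC(=O)OC
F2 | step 16 | (Z)-2-iodovinyl analogue of 20 (C10–I cis to C12 across C10=C11) | CCCCC/C=C\C[C@@](OC(C)=O)(/C=C\I)[C@@H](COCc1ccc(OC)cc1)C/C=C/[C@@H](OC(C)=O)CCC(=O)OC
F3 | step 16 | (Z)-2-iodovinyl analogue of 21 (free C9 alcohol) | CCCCC/C=C\C[C@@](OC(C)=O)(/C=C\I)[C@@H](CO)C/C=C/[C@@H](OC(C)=O)CCC(=O)OC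
F4 | step 16 | (Z)-2-iodovinyl analogue of 22 (C9 aldehyde) | CCCCC/C=C\C[C@@](OC(C)=O)(/C=C\I)[C@@H](C=O)C/C=C/[C@@H](OC(C)=O)CCC(=O)OC
F5 | step 16 | C9 alcohol of 23 (2-hydroxycyclopent-3-enyl compound, both C9 epimers) | CCCCC/C=C\C[C@@]1(OC(C)=O)C=CC(O)[C@H]1C/C=C/[C@H](CCC(=O)OC)OC(C)=O
F6 | step 10 | S-ethyl thiol ester of the C14 acid, with C12 tertiary alcohol, silylated alkyne, C9 PMB ether and C1–C4 lactone | CCSC(=O)C[C@@](O)(C#C[Si](C)(C)C)[C@@H](COCc1ccc(OC)cc1)C/C=C/[C@@H]1CCC(=O)O1
F7 | step 10 | O12-trimethylsilyl ether of F6 | CCSC(=O)C[C@@](O[Si](C)(C)C)(C#C[Si](C)(C)C)[C@@H](COCc1ccc(OC)cc1)C/C=C/[C@@H]1CCC(=O)O1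
F8 | step 10 | C14 aldehyde from F7 | O=CC[C@@](O[Si](C)(C)C)(C#C[Si](C)(C)C)[C@@H](COCc1ccc(OC)cc1)C/C=C/[C@@H]1CCC(=O)O1
F9 | step 10 | O12-trimethylsilyl ether of 17 | CCCCC/C=C\C[C@@](O[Si](C)(C)C)(C#C[Si](C)(C)C)[C@@H](COCc1ccc(OC)cc1)C/C=C/[C@@H]1CCC(=O)O1
F10 | step 7 | (2R,4E)-2-{[(4-methoxybenzyl)oxy]methyl}-5-[(2S)-5-oxotetrahydrofuran-2-yl]pent-4-enal | O=C[C@@H](COCc1ccc(OC)cc1)C/C=C/[C@@H]1CCC(=O)O1
F11 | step 7 | C12 alcohol of 12 (propargylic alcohol, both C12 epimers) | C[Si](C)(C)C#CC(O)[C@@H](COCc1ccc(OC)cc1)C/C=C/[C@@H]1CCC(=O)O1
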